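**Retrosynthetic overview**
- Butenolide ring (formed last): unveiled from a 3-furyl group by singlet-oxygen oxidation and borohydride reduction, after acetylation of the neighbouring carbinol.
- α-Alkylidene-γ-butyrolactone ring (formed first): Z-selective Still–Gennari olefination of a C11 dienal (fragment 1) with an α-branched trifluoroethyl phosphonate (fragment 2), then desilylative lactonisation.
- Fragment 1: two isopropenyl-Grignard / Johnson–Claisen cycles build both (E)-trisubstituted olefins from a β-silyloxy aldehyde; its carbinol centre comes from Ru-catalysed asymmetric transfer hydrogenation of a furyl β-keto ester.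
- Fragment 2: C-alkylation of the phosphonoacetate by a primary triflate; its oxygenated stereocentre is set by ketoreductase reduction of a 2-oxo ester.

Assumption: compounds 1, 5, 7, 15, 16 and 23 are catalogue chemicals, and the (R)-selective ketoreductase is picked from a commercial screening panel.

**Step 1**
Reactants: 1 ethyl 3-(furan-3-yl)-3-oxopropanoate
Product: 2 ethyl (3R)-3-(furan-3-yl)-3-hydroxypropanoate
Conditions: [RuCl(p-cymene)((R,R)-TsDPEN)] (0.5 mol%), HCO2H/Et3N (5:2), DMF, 30 °C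
Reagents that add atoms: none
Why: Noyori asymmetric transfer hydrogenation of an aryl-type (3-furyl) ketone; the (R,R)-catalyst delivers hydride through the six-membered outer-sphere transition state (arene CH/π contact with the furan) and sets the carbinol as R.

**Step 2**
Reactants: 2 ethyl (3R)-3-(furan-3-yl)-3-hydroxypropanoate
Product: 3 ethyl (3R)-3-[(tert-butyldimethylsilyl)oxy]-3-(furan-3-yl)propanoate
Conditions: tBuMe2SiCl, imidazole, DMF, rt
Reagents that add atoms: tert-butyldimethylsilyl chloride CC(C)(C)[Si](C)(C)Cl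
Why: Standard silyl ether protection of the carbinol for the organometallic and Claisen steps; the stereocentre is not touched.

**Step 3**
Reactants: 3 ethyl (3R)-3-[(tert-butyldimethylsilyl)oxy]-3-(furan-3-yl)propanoate
Product: 4 (3R)-3-[(tert-butyldimethylsilyl)oxy]-3-(furan-3-yl)propanal
Conditions: iBu2AlH (1.1 equiv), CH2Cl2, −78 °C; aq. potassium sodium tartrate
Reagents that add atoms: none
Why: Partial ester reduction; the tetrahedral aluminium hemiacetal is stable at −78 °C and releases the aldehyde only on work-up.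

**Step 4**
Reactants: 4 (3R)-3-[(tert-butyldimethylsilyl)oxy]-3-(furan-3-yl)propanal; 5 isopropenylmagnesium bromide
Product: 6 (3RS,5R)-5-[(tert-butyldimethylsilyl)oxy]-5-(furan-3-yl)-2-methylpent-1-en-3-ol
Conditions: THF, −78 → 0 °C; aq. NH4Cl
Reagents that add atoms: none
Why: Grignard 1,2-addition to the aldehyde; the new carbinol forms as an epimer mixture that is erased in the next step.

**Step 5**
Reactants: 6 (3RS,5R)-5-[(tert-butyldimethylsilyl)oxy]-5-(furan-3-yl)-2-methylpent-1-en-3-ol; 7 triethyl orthoacetate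
Product: 9 ethyl (4E,7R)-7-[(tert-butyldimethylsilyl)oxy]-7-(furan-3-yl)-4-methylhept-4-enoate, via ketene acetal 8 (not isolated)
Conditions: MeC(OEt)3 (7 equiv), EtCO2H (0.1 equiv), 140 °C, EtOH distilled off
Reagents that add atoms: none
Why: Johnson–Claisen orthoester rearrangement; the chair transition state with the side chain equatorial gives the (E)-trisubstituted olefin (typically ≥95:5), and both carbinol epimers converge.

**Step 6**
Reactants: 9 ethyl (4E,7R)-7-[(tert-butyldimethylsilyl)oxy]-7-(furan-3-yl)-4-methylhept-4-enoate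
Product: 10 (4E,7R)-7-[(tert-butyldimethylsilyl)oxy]-7-(furan-3-yl)-4-methylhept-4-enal
Conditions: iBu2AlH (1.1 equiv), CH2Cl2/toluene, −78 °C; aq. potassium sodium tartrate
Reagents that add atoms: none
Why: Partial ester reduction through the low-temperature aluminium hemiacetal; the olefin and silyl ether are inert.

**Step 7**
Reactants: 10 (4E,7R)-7-[(tert-butyldimethylsilyl)oxy]-7-(furan-3-yl)-4-methylhept-4-enal; 5 isopropenylmagnesium bromide
Product: 11 (3RS,6E,9R)-9-[(tert-butyldimethylsilyl)oxy]-9-(furan-3-yl)-2,6-dimethylnona-1,6-dien-3-ol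
Conditions: THF, −78 → 0 °C; aq. NH4Cl
Reagents that add atoms: none
Why: Grignard 1,2-addition; the carbinol configuration is again irrelevant because it is destroyed in the following rearrangement.

**Step 8**
Reactants: 11 (3RS,6E,9R)-9-[(tert-butyldimethylsilyl)oxy]-9-(furan-3-yl)-2,6-dimethylnona-1,6-dien-3-ol; 7 triethyl orthoacetate
Product: 13 ethyl (4E,8E,11R)-11-[(tert-butyldimethylsilyl)oxy]-11-(furan-3-yl)-4,8-dimethylundeca-4,8-dienoate, via ketene acetal 12 (not isolated)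
Conditions: MeC(OEt)3 (7 equiv), EtCO2H (0.1 equiv), 140 °C, EtOH distilled off
Reagents that add atoms: none
Why: Second Johnson–Claisen rearrangement; the same chair-controlled [3,3] shift installs the second (E)-trisubstituted olefin.

**Step 9**
Reactants: 13 ethyl (4E,8E,11R)-11-[(tert-butyldimethylsilyl)oxy]-11-(furan-3-yl)-4,8-dimethylundeca-4,8-dienoate
Product: 14 (4E,8E,11R)-11-[(tert-butyldimethylsilyl)oxy]-11-(furan-3-yl)-4,8-dimethylundeca-4,8-dienal
Conditions: iBu2AlH (1.1 equiv), CH2Cl2/toluene, −78 °C; aq. potassium sodium tartrate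
Reagents that add atoms: none
Why: Partial ester reduction via the stable tetrahedral aluminium adduct gives the aldehyde for the olefination.

**Step 10**
Reactants: 15 diethyl oxalate; 16 (2-methylprop-1-en-1-yl)magnesium bromide
Product: 17 ethyl 4-methyl-2-oxopent-3-enoate
Conditions: 16 added to 15 (2 equiv), THF/Et2O, −78 °C; cold aq. NH4Cl
Reagents that add atoms: none
Why: Mono-acylation of the alkenyl Grignard reagent; the chelated tetrahedral adduct persists at −78 °C, so only one ester of the excess oxalate reacts.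

**Step 11**
Reactants: 17 ethyl 4-methyl-2-oxopent-3-enoate
Product: 18 ethyl (2R)-2-hydroxy-4-methylpent-3-enoate
Conditions: (R)-selective ketoreductase, NADP+ (cat.), iPrOH (10% v/v), KH2PO4/K2HPO4 buffer pH 7.0, 30 °C
Reagents that add atoms: none
Why: Enzymatic carbonyl reduction by a ketoreductase; NADPH hydride is delivered to one face of the activated 2-oxo ester in the chiral active site, setting C2 as R (>99% ee expected) without touching the C=C, while isopropanol regenerates the cofactor.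

**Step 12**
Reactants: 18 ethyl (2R)-2-hydroxy-4-methylpent-3-enoate
Product: 19 ethyl (2R)-2-[(tert-butyldimethylsilyl)oxy]-4-methylpent-3-enoate
Conditions: tBuMe2SiCl, imidazole, DMF, rt
Reagents that add atoms: tert-butyldimethylsilyl chloride CC(C)(C)[Si](C)(C)Cl
Why: Silyl ether formation under near-neutral conditions protects the allylic alcohol without epimerising the α-centre.

**Step 13**
Reactants: 19 ethyl (2R)-2-[(tert-butyldimethylsilyl)oxy]-4-methylpent-3-enoate
Product: 21 (2R)-2-[(tert-butyldimethylsilyl)oxy]-4-methylpent-3-en-1-ol, via silyloxy aldehyde 20 (not isolated)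
Conditions: iBu2AlH (2.5 equiv), CH2Cl2, −78 → −20 °C; aq. potassium sodium tartrate
Reagents that add atoms: none
Why: Exhaustive hydride reduction of the ester through the aldehyde; the non-basic aluminium alkoxides cause neither epimerisation nor 1,2-silyl migration.

**Step 14**
Reactants: 21 (2R)-2-[(tert-butyldimethylsilyl)oxy]-4-methylpent-3-en-1-ol
Product: 22 (2R)-2-[(tert-butyldimethylsilyl)oxy]-4-methylpent-3-en-1-yl trifluoromethanesulfonate
Conditions: (CF3SO2)2O (1.2 equiv), 2,6-lutidine (1.5 equiv), CH2Cl2, −78 °C; cold work-up, used at once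
Reagents that add atoms: trifluoromethanesulfonic anhydride O=S(=O)(OS(=O)(=O)C(F)(F)F)C(F)(F)F
Why: O-Sulfonylation of the primary alcohol gives a leaving group reactive enough to offset the retarding β-silyloxy branch.

**Step 15**
Reactants: 22 (2R)-2-[(tert-butyldimethylsilyl)oxy]-4-methylpent-3-en-1-yl trifluoromethanesulfonate; 23 methyl 2-[bis(2,2,2-trifluoroethoxy)phosphoryl]acetate
Product: 24 methyl (2RS,4S)-2-[bis(2,2,2-trifluoroethoxy)phosphoryl]-4-[(tert-butyldimethylsilyl)oxy]-6-methylhept-5-enoate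
Conditions: 23 (2.0 equiv), NaH (1.9 equiv), THF, 0 °C; then 22, THF/DMPU, −20 °C → rt
Reagents that add atoms: none
Why: SN2 C-alkylation of the stabilised phosphonoacetate carbanion by a primary triflate (malonate-type alkylation); the oxygenated centre is untouched (its descriptor becomes S only through the priority change), and C2 forms as an inconsequential epimer mixture.

**Step 16**
Reactants: 14 (4E,8E,11R)-11-[(tert-butyldimethylsilyl)oxy]-11-(furan-3-yl)-4,8-dimethylundeca-4,8-dienal; 24 methyl (2RS,4S)-2-[bis(2,2,2-trifluoroethoxy)phosphoryl]-4-[(tert-butyldimethylsilyl)oxy]-6-methylhept-5-enoate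
Product: 25 methyl (2Z,6E,10E,13R)-13-[(tert-butyldimethylsilyl)oxy]-2-[(2S)-2-[(tert-butyldimethylsilyl)oxy]-4-methylpent-3-en-1-yl]-13-(furan-3-yl)-6,10-dimethyltrideca-2,6,10-trienoate
Conditions: 24 (1.3 equiv), KN(SiMe3)2 (1.25 equiv), 18-crown-6 (4 equiv), THF, −78 °C; then 14, −78 → −40 °C
Reagents that add atoms: none
Why: Still–Gennari variant of the Horner–Wadsworth–Emmons olefination; with the trifluoroethyl phosphonate and a dissociated potassium counter-ion, elimination from the kinetic adduct outruns reversal and gives the (Z)-enoate (chain cis to CO2Me), the minor (E)-isomer being removed by chromatography.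

**Step 17**
Reactants: 25 methyl (2Z,6E,10E,13R)-13-[(tert-butyldimethylsilyl)oxy]-2-[(2S)-2-[(tert-butyldimethylsilyl)oxy]-4-methylpent-3-en-1-yl]-13-(furan-3-yl)-6,10-dimethyltrideca-2,6,10-trienoate
Product: 27 (3Z,5S)-3-[(4E,8E,11R)-11-(furan-3-yl)-11-hydroxy-4,8-dimethylundeca-4,8-dien-1-ylidene]-5-(2-methylprop-1-en-1-yl)oxolan-2-one, via dihydroxy ester 26 (not isolated)
Conditions: Bu4NF (3 equiv), AcOH (3 equiv), THF, 0 °C → rt; then pyridinium p-toluenesulfonate (0.1 equiv), CH2Cl2, rt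
Reagents that add atoms: none
Why: Fluoride desilylation followed by 5-exo-trig lactonisation of the freed γ-hydroxy ester; no bond at either stereocentre or olefin is broken, and the buffer prevents base-mediated Z→E isomerisation.

**Step 18**
Reactants: 27 (3Z,5S)-3-[(4E,8E,11R)-11-(furan-3-yl)-11-hydroxy-4,8-dimethylundeca-4,8-dien-1-ylidene]-5-(2-methylprop-1-en-1-yl)oxolan-2-one
Product: 28 (1R,3E,7E)-1-(furan-3-yl)-4,8-dimethyl-11-[(3Z,5S)-5-(2-methylprop-1-en-1-yl)-2-oxooxolan-3-ylidene]undeca-3,7-dien-1-yl acetate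
Conditions: Ac2O, pyridine, CH2Cl2, 0 °C → rt
Reagents that add atoms: acetic anhydride CC(=O)OC(C)=O
Why: O-Acetylation of the secondary alcohol by nucleophilic acyl substitution; pyridine alone is used so that no strong nucleophile isomerises the alkylidene lactone by conjugate addition.

**Step 19**
Reactants: 28 (1R,3E,7E)-1-(furan-3-yl)-4,8-dimethyl-11-[(3Z,5S)-5-(2-methylprop-1-en-1-yl)-2-oxooxolan-3-ylidene]undeca-3,7-dien-1-yl acetate
Product: 30 (1R,3E,7E)-1-(2-hydroxy-5-oxo-2,5-dihydrofuran-3-yl)-4,8-dimethyl-11-[(3Z,5S)-5-(2-methylprop-1-en-1-yl)-2-oxooxolan-3-ylidene]undeca-3,7-dien-1-yl acetate, via furan endoperoxide 29 (not isolated)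
Conditions: O2, 5,10,15,20-tetraphenylporphyrin (1 mol%), iPr2NEt (10 equiv), CH2Cl2, −78 °C, visible light; then warm to rt
Reagents that add atoms: oxygen O=O
Why: Singlet-oxygen [4+2] cycloaddition to the furan (much faster at −78 °C than the ene reaction of the trisubstituted alkenes), then Kornblum–DeLaMare-type opening in which the hindered amine removes the bridgehead hydrogen remote from the side chain, giving the 4-substituted 5-hydroxybutenolide regioselectively (hemiacetal epimers).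

**Step 20**
Reactants: 30 (1R,3E,7E)-1-(2-hydroxy-5-oxo-2,5-dihydrofuran-3-yl)-4,8-dimethyl-11-[(3Z,5S)-5-(2-methylprop-1-en-1-yl)-2-oxooxolan-3-ylidene]undeca-3,7-dien-1-yl acetate
Product: 32 (1R,3E,7E)-4,8-dimethyl-11-[(3Z,5S)-5-(2-methylprop-1-en-1-yl)-2-oxooxolan-3-ylidene]-1-(5-oxo-2,5-dihydrofuran-3-yl)undeca-3,7-dien-1-yl acetate, via hydroxy acid 31 (not isolated)
Conditions: NaBH4 (1.5 equiv), EtOH, 0 °C, 15 min; then dilute aq. HCl to pH 3, rt
Reagents that add atoms: none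
Why: Chemoselective borohydride reduction of the ring-opened formyl carboxylate tautomer, then acid-induced lactonisation of the 4-hydroxy acid to the butenolide; the acetate and the β-substituted alkylidene lactone are inert to NaBH4 in EtOH at 0 °C over this short time.

**Compound list**
1 | ethyl 3-(furan-3-yl)-3-oxopropanoate | CCOC(=O)CC(=O)c1ccoc1 | starting material
2 | ethyl (3R)-3-(furan-3-yl)-3-hydroxypropanoate | O[C@H](CC(=O)OCC)c1ccoc1 | intermediate
3 | ethyl (3R)-3-[(tert-butyldimethylsilyl)oxy]-3-(furan-3-yl)propanoate | CC(C)(C)[Si](C)(C)O[C@H](CC(=O)OCC)c1ccoc1 | intermediate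
4 | (3R)-3-[(tert-butyldimethylsilyl)oxy]-3-(furan-3-yl)propanal | CC(C)(C)[Si](C)(C)O[C@H](CC=O)c1ccoc1 | intermediate
5 | isopropenylmagnesium bromide | CC(=C)[Mg]Br | starting material
6 | (3RS,5R)-5-[(tert-butyldimethylsilyl)oxy]-5-(furan-3-yl)-2-methylpent-1-en-3-ol | CC(C)(C)[Si](C)(C)O[C@H](CC(O)C(C)=C)c1ccoc1 | intermediate
7 | triethyl orthoacetate | CCOC(C)(OCC)OCC | starting material
8 | ketene acetal: 3-[(1R)-1-[(tert-butyldimethylsilyl)oxy]-3-[(1-ethoxyethenyl)oxy]-4-methylpent-4-en-1-yl]furan | CC(C)(C)[Si](C)(C)O[C@H](CC(OC(=C)OCC)C(C)=C)c1ccoc1 | intermediate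
9 | ethyl (4E,7R)-7-[(tert-butyldimethylsilyl)oxy]-7-(furan-3-yl)-4-methylhept-4-enoate | CC(C)(C)[Si](C)(C)O[C@H](C/C=C(\C)CCC(=O)OCC)c1ccoc1 | intermediate
10 | (4E,7R)-7-[(tert-butyldimethylsilyl)oxy]-7-(furan-3-yl)-4-methylhept-4-enal | CC(C)(C)[Si](C)(C)O[C@H](C/C=C(\C)CCC=O)c1ccoc1 | intermediate
11 | (3RS,6E,9R)-9-[(tert-butyldimethylsilyl)oxy]-9-(furan-3-yl)-2,6-dimethylnona-1,6-dien-3-ol | CC(C)(C)[Si](C)(C)O[C@H](C/C=C(\C)CCC(O)C(C)=C)c1ccoc1 | intermediate
12 | ketene acetal: 3-[(1R,3E)-1-[(tert-butyldimethylsilyl)oxy]-7-[(1-ethoxyethenyl)oxy]-4,8-dimethylnona-3,8-dien-1-yl]furan | CC(C)(C)[Si](C)(C)O[C@H](C/C=C(\C)CCC(OC(=C)OCC)C(C)=C)c1ccoc1 | intermediate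
13 | ethyl (4E,8E,11R)-11-[(tert-butyldimethylsilyl)oxy]-11-(furan-3-yl)-4,8-dimethylundeca-4,8-dienoate | CC(C)(C)[Si](C)(C)O[C@H](C/C=C(\C)CC/C=C(\C)CCC(=O)OCC)c1ccoc1 | intermediate
14 | (4E,8E,11R)-11-[(tert-butyldimethylsilyl)oxy]-11-(furan-3-yl)-4,8-dimethylundeca-4,8-dienal | CC(C)(C)[Si](C)(C)O[C@H](C/C=C(\C)CC/C=C(\C)CCC=O)c1ccoc1 | intermediate
15 | diethyl oxalate | CCOC(=O)C(=O)OCC | starting material
16 | (2-methylprop-1-en-1-yl)magnesium bromide | CC(C)=C[Mg]Br | starting material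
17 | ethyl 4-methyl-2-oxopent-3-enoate | CCOC(=O)C(=O)C=C(C)C | intermediate
18 | ethyl (2R)-2-hydroxy-4-methylpent-3-enoate | CCOC(=O)[C@@H](C=C(C)C)O | intermediate
19 | ethyl (2R)-2-[(tert-butyldimethylsilyl)oxy]-4-methylpent-3-enoate | CCOC(=O)[C@@H](C=C(C)C)O[Si](C)(C)C(C)(C)C | intermediate
20 | silyloxy aldehyde: (2R)-2-[(tert-butyldimethylsilyl)oxy]-4-methylpent-3-enal | O=C[C@@H](C=C(C)C)O[Si](C)(C)C(C)(C)C | intermediate
21 | (2R)-2-[(tert-butyldimethylsilyl)oxy]-4-methylpent-3-en-1-ol | OC[C@@H](C=C(C)C)O[Si](C)(C)C(C)(C)C | intermediate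
22 | (2R)-2-[(tert-butyldimethylsilyl)oxy]-4-methylpent-3-en-1-yl trifluoromethanesulfonate | O=S(=O)(OC[C@@H](C=C(C)C)O[Si](C)(C)C(C)(C)C)C(F)(F)F | intermediate
23 | methyl 2-[bis(2,2,2-trifluoroethoxy)phosphoryl]acetate | COC(=O)CP(=O)(OCC(F)(F)F)OCC(F)(F)F | starting material
24 | methyl (2RS,4S)-2-[bis(2,2,2-trifluoroethoxy)phosphoryl]-4-[(tert-butyldimethylsilyl)oxy]-6-methylhept-5-enoate | COC(=O)C(C[C@@H](C=C(C)C)O[Si](C)(C)C(C)(C)C)P(=O)(OCC(F)(F)F)OCC(F)(F)F | intermediate
25 | methyl (2Z,6E,10E,13R)-13-[(tert-butyldimethylsilyl)oxy]-2-[(2S)-2-[(tert-butyldimethylsilyl)oxy]-4-methylpent-3-en-1-yl]-13-(furan-3-yl)-6,10-dimethyltrideca-2,6,10-trienoate | CC(C)(C)[Si](C)(C)O[C@H](C/C=C(\C)CC/C=C(\C)CC/C=C(/C[C@@H](C=C(C)C)O[Si](C)(C)C(C)(C)C)C(=O)OC)c1ccoc1 | intermediate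
26 | dihydroxy ester: methyl (2Z,6E,10E,13R)-13-(furan-3-yl)-13-hydroxy-2-[(2S)-2-hydroxy-4-methylpent-3-en-1-yl]-6,10-dimethyltrideca-2,6,10-trienoate | O[C@H](C/C=C(\C)CC/C=C(\C)CC/C=C(/C[C@@H](C=C(C)C)O)C(=O)OC)c1ccoc1 | intermediate
27 | (3Z,5S)-3-[(4E,8E,11R)-11-(furan-3-yl)-11-hydroxy-4,8-dimethylundeca-4,8-dien-1-ylidene]-5-(2-methylprop-1-en-1-yl)oxolan-2-one | O[C@H](C/C=C(\C)CC/C=C(\C)CC/C=C1/C[C@@H](C=C(C)C)OC1=O)c1ccoc1 | intermediate
28 | (1R,3E,7E)-1-(furan-3-yl)-4,8-dimethyl-11-[(3Z,5S)-5-(2-methylprop-1-en-1-yl)-2-oxooxolan-3-ylidene]undeca-3,7-dien-1-yl acetate | CC(=O)O[C@H](C/C=C(\C)CC/C=C(\C)CC/C=C1/C[C@@H](C=C(C)C)OC1=O)c1ccoc1 | intermediate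
29 | furan endoperoxide: (1R,3E,7E)-4,8-dimethyl-11-[(3Z,5S)-5-(2-methylprop-1-en-1-yl)-2-oxooxolan-3-ylidene]-1-(2,3,7-trioxabicyclo[2.2.1]hept-5-en-5-yl)undeca-3,7-dien-1-yl acetate | CC(=O)O[C@H](C/C=C(\C)CC/C=C(\C)CC/C=C1/C[C@@H](C=C(C)C)OC1=O)C1=CC2OOC1O2 | intermediate
30 | (1R,3E,7E)-1-(2-hydroxy-5-oxo-2,5-dihydrofuran-3-yl)-4,8-dimethyl-11-[(3Z,5S)-5-(2-methylprop-1-en-1-yl)-2-oxooxolan-3-ylidene]undeca-3,7-dien-1-yl acetate | CC(=O)O[C@H](C/C=C(\C)CC/C=C(\C)CC/C=C1/C[C@@H](C=C(C)C)OC1=O)C1=CC(=O)OC1O | intermediate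
31 | hydroxy acid: (2E)-3-[(1R,3E,7E)-1-acetoxy-4,8-dimethyl-11-[(3Z,5S)-5-(2-methylprop-1-en-1-yl)-2-oxooxolan-3-ylidene]undeca-3,7-dien-1-yl]-4-hydroxybut-2-enoic acid | CC(=O)O[C@H](C/C=C(\C)CC/C=C(\C)CC/C=C1/C[C@@H](C=C(C)C)OC1=O)/C(CO)=C/C(=O)O | intermediate
32 | (1R,3E,7E)-4,8-dimethyl-11-[(3Z,5S)-5-(2-methylprop-1-en-1-yl)-2-oxooxolan-3-ylidene]-1-(5-oxo-2,5-dihydrofuran-3-yl)undeca-3,7-dien-1-yl acetate | CC(=O)O[C@H](C/C=C(\C)CC/C=C(\C)CC/C=C1/C[C@@H](C=C(C)C)OC1=O)C1=CC(=O)OC1 | target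

**Totals**
Total step count: 20. Longest linear sequence: 14 steps (1 → 32 through steps 1–9 and 16–20); the fragment 2 branch is steps 10–15.

**Three steps most likely to fail**

Step 15 (alkylation of the weakly nucleophilic phosphonoacetate by a β-silyloxy triflate; slow substitution or triflate decomposition). The fallback sets out from 16 and 23 and comes back at 24; it creates the stereocentre after, not before, the carbon–carbon bond. Grignard reagent 16 is added at −78 °C to 2-chloro-N-methoxy-N-methylacetamide (Weinreb ketone synthesis) to give 1-chloro-4-methylpent-3-en-2-one F1. The sodium salt of 23 (NaH, THF, NaI cat.) is C-alkylated by this α-chloroketone, a far better electrophile, to give methyl 2-[bis(2,2,2-trifluoroethoxy)phosphoryl]-6-methyl-4-oxohept-5-enoate F2. A ketoreductase selected for the (4S)-alcohol (NADP+, iPrOH, pH 7) reduces the enone carbonyl to methyl (2RS,4S)-2-[bis(2,2,2-trifluoroethoxy)phosphoryl]-4-hydroxy-6-methylhept-5-enoate F3. This is silylated at once (tBuMe2SiOSO2CF3, 2,6-lutidine, −78 °C), before it can lactonise, to give 24.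

Step 16 (Z-selectivity and conversion with the bulky α-branched phosphonate). The fallback sets out from 22 and 14 and comes back at 27; the lactone carbonyl now comes from CO and the olefin geometry from a vinyl iodide. Ph3P=CH2 (from Ph3PCH3Br and n-BuLi) is alkylated by 22 to give [(3S)-3-[(tert-butyldimethylsilyl)oxy]-5-methylhex-4-en-1-yl]triphenylphosphonium trifluoromethanesulfonate F4. Deprotonation (NaN(SiMe3)2), iodination (I2, −78 °C), a second deprotonation and Wittig reaction with 14 (Stork–Zhao-type α-iodo ylide olefination) give the (Z)-vinyl iodide 3-[(1R,3E,7E,11Z,14S)-1,14-bis[(tert-butyldimethylsilyl)oxy]-12-iodo-4,8,16-trimethylheptadeca-3,7,11,15-tetraen-1-yl]furan F5. Bu4NF removes both silyl groups to give (1R,3E,7E,11Z,14S)-1-(furan-3-yl)-12-iodo-4,8,16-trimethylheptadeca-3,7,11,15-tetraene-1,14-diol F6. Carbonylative lactonisation (Pd(PPh3)4, zerovalent palladium, 5 mol%, CO 1 atm, Et3N, MeCN, 50 °C) proceeds with retention of the olefin geometry and gives 27.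

Step 19 (competing ene reactions of the four trisubstituted alkenes with singlet oxygen, and regiocontrol of the endoperoxide opening). The fallback sets out from 28 and comes back at 32, replacing steps 19 and 20 with no singlet oxygen and no hydride. Sterically controlled C–H borylation ([Ir(OMe)(cod)]2, 4,4'-di-tert-butyl-2,2'-bipyridine, bis(pinacolato)diboron, THF/hexane, rt) at the furan α-position remote from the side chain gives (1R,3E,7E)-4,8-dimethyl-11-[(3Z,5S)-5-(2-methylprop-1-en-1-yl)-2-oxooxolan-3-ylidene]-1-[5-(4,4,5,5-tetramethyl-1,3,2-dioxaborolan-2-yl)furan-3-yl]undeca-3,7-dien-1-yl acetate F7. Oxidation (NaBO3·4H2O, THF/H2O, 0 °C) gives the 2-hydroxyfuran, which tautomerises (Et3N cat.) to the conjugated butenolide 32.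

**Further compounds**
F1 | step 15 | 1-chloro-4-methylpent-3-en-2-one | CC(C)=CC(=O)CCl
F2 | step 15 | methyl 2-[bis(2,2,2-trifluoroethoxy)phosphoryl]-6-methyl-4-oxohept-5-enoate | COC(=O)C(CC(=O)C=C(C)C)P(=O)(OCC(F)(F)F)OCC(F)(F)F
F3 | step 15 | methyl (2RS,4S)-2-[bis(2,2,2-trifluoroethoxy)phosphoryl]-4-hydroxy-6-methylhept-5-enoate | COC(=O)C(C[C@@H](C=C(C)C)O)P(=O)(OCC(F)(F)F)OCC(F)(F)F
F4 | step 16 | [(3S)-3-[(tert-butyldimethylsilyl)oxy]-5-methylhex-4-en-1-yl]triphenylphosphonium trifluoromethanesulfonate | C(C[C@@H](C=C(C)C)O[Si](C)(C)C(C)(C)C)[P+](c1ccccc1)(c1ccccc1)c1ccccc1.[O-]S(=O)(=O)C(F)(F)F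
F5 | step 16 | 3-[(1R,3E,7E,11Z,14S)-1,14-bis[(tert-butyldimethylsilyl)oxy]-12-iodo-4,8,16-trimethylheptadeca-3,7,11,15-tetraen-1-yl]furan | CC(C)(C)[Si](C)(C)O[C@H](C/C=C(\C)CC/C=C(\C)CC/C=C(\I)C[C@@H](C=C(C)C)O[Si](C)(C)C(C)(C)C)c1ccoc1
F6 | step 16 | (1R,3E,7E,11Z,14S)-1-(furan-3-yl)-12-iodo-4,8,16-trimethylheptadeca-3,7,11,15-tetraene-1,14-diol | O[C@H](C/C=C(\C)CC/C=C(\C)CC/C=C(\I)C[C@@H](C=C(C)C)O)c1ccoc1
F7 | step 19 | (1R,3E,7E)-4,8-dimethyl-11-[(3Z,5S)-5-(2-methylprop-1-en-1-yl)-2-oxooxolan-3-ylidene]-1-[5-(4,4,5,5-tetramethyl-1,3,2-dioxaborolan-2-yl)furan-3-yl]undeca-3,7-dien-1-yl acetate | CC(=O)O[C@H](C/C=C(\C)CC/C=C(\C)CC/C=C1/C[C@@H](C=C(C)C)OC1=O)c1coc(B2OC(C)(C)C(C)(C)O2)c1
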